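**Retrosynthetic overview**

1. The strategy rests on the depside ester C1(=O)–O–C4'. Its carbonyl carbon C1 (ring A) is flanked by C2–OH and C6–CH3, whereas C4' (ring B) is para to the C1' carboxyl and ortho to the C3' methyl.
2. Key disconnection: the O–C4' bond, cut on the aryl side. This gives the ring A carboxylic acid 6 and the ring B aryl(2,4,6-trimethoxyphenyl)iodonium tosylate 15, so the crowded carbonyl is never attacked.
3. Ring A acid 6 comes from orsellinic acid: allyl ester, C3 formylation, O4 methylation, O2 benzylation, deallylation.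
4. Ring B salt 15 comes from methyl atrarate: 4'-triflate, boronate, iodide, saponification, double benzylation, oxidation at iodine in the presence of 1,3,5-trimethoxybenzene.
5. No ring is formed (both benzene rings are bought). One hydrogenolysis of three benzyl groups ends the route.

Key step: step 12

Assumption: orsellinic acid (free acid) is taken as the commercial ring A starting material and is carried as its allyl ester, so that the doubly ortho-substituted carboxyl can be freed without hydroxide in the presence of the aldehyde.

**Route**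

Step 1
Reactants: 1 orsellinic acid (2,4-dihydroxy-6-methylbenzoic acid)
Product: 2 allyl 2,4-dihydroxy-6-methylbenzoate
Conditions: allyl bromide (1.05 equiv), KHCO3, DMF, rt
Reagents that add atoms: allyl bromide C=CCBr
Why: Carboxylate SN2 alkylation, in which KHCO3 deprotonates only the carboxylic acid, so the ester forms while both phenols stay free.

Step 2
Reactants: 2 allyl 2,4-dihydroxy-6-methylbenzoate
Product: 3 allyl 3-formyl-2,4-dihydroxy-6-methylbenzoate
Conditions: Cl2CHOMe, TiCl4, CH2Cl2, −10 to 0 °C; then ice-cold 1 M HCl
Reagents that add atoms: dichloromethyl methyl ether COC(Cl)Cl; water O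
Why: Rieche formylation, in which TiCl4 bound to the phenol oxygens of the chelated 2,4-dihydroxybenzoate should direct the electrophile to C3 between the two hydroxyls, the usual site of formylation of orsellinate esters.

Step 3
Reactants: 3 allyl 3-formyl-2,4-dihydroxy-6-methylbenzoate
Product: 4 allyl 3-formyl-2-hydroxy-4-methoxy-6-methylbenzoate
Conditions: MeI (1.05 equiv), K2CO3, acetone, rt
Reagents that add atoms: iodomethane CI
Why: Williamson etherification, selective for O4 because the C4 hydroxyl (para to the ester) is more acidic and more accessible than the C2 hydroxyl, which is held between the ester and aldehyde carbonyls.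

Step 4
Reactants: 4 allyl 3-formyl-2-hydroxy-4-methoxy-6-methylbenzoate
Product: 5 allyl 2-(benzyloxy)-3-formyl-4-methoxy-6-methylbenzoate
Conditions: BnBr, K2CO3, DMF, 60 °C
Reagents that add atoms: benzyl bromide BrCc1ccccc1
Why: Williamson etherification under more forcing conditions should benzylate the remaining chelated C2 hydroxyl, the only nucleophilic site left in 4.

Step 5
Reactants: 5 allyl 2-(benzyloxy)-3-formyl-4-methoxy-6-methylbenzoate
Product: 6 2-(benzyloxy)-3-formyl-4-methoxy-6-methylbenzoic acid
Conditions: Pd(PPh3)4 (5 mol %), sodium 4-toluenesulfinate, THF/MeOH, rt; then 1 M HCl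
Reagents that add atoms: none
Why: Tsuji–Trost deallylation, in which zerovalent palladium ionises the allyl ester to a π-allyl complex that sulfinate captures as the allyl sulfone, so the hindered carboxyl is freed without hydroxide and the aldehyde, benzyl ether and methyl ether are untouched.

Step 6
Reactants: 7 methyl atrarate (methyl 2,4-dihydroxy-3,6-dimethylbenzoate)
Product: 8 methyl 2-hydroxy-3,6-dimethyl-4-[(trifluoromethylsulfonyl)oxy]benzoate
Conditions: Tf2O (1.1 equiv), pyridine, CH2Cl2, −10 to 0 °C
Reagents that add atoms: trifluoromethanesulfonic anhydride O=S(=O)(OS(=O)(=O)C(F)(F)F)C(F)(F)F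
Why: O-sulfonylation, selective for the free C4' hydroxyl because the C2' hydroxyl is hydrogen-bonded to the ester and flanked on both sides.

Step 7
Reactants: 8 methyl 2-hydroxy-3,6-dimethyl-4-[(trifluoromethylsulfonyl)oxy]benzoate
Product: 9 methyl 2-hydroxy-3,6-dimethyl-4-(4,4,5,5-tetramethyl-1,3,2-dioxaborolan-2-yl)benzoate
Conditions: B2pin2, PdCl2(dppf) (5 mol %), KOAc, 1,4-dioxane, 90 °C
Reagents that add atoms: bis(pinacolato)diboron CC1(C)OB(B2OC(C)(C)C(C)(C)O2)OC1(C)C
Why: Miyaura borylation (oxidative addition of zerovalent palladium into the aryl triflate, acetate-assisted transmetalation with the diboron), which tolerates the chelated phenol and the ester under the weak base KOAc.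

Step 8
Reactants: 9 methyl 2-hydroxy-3,6-dimethyl-4-(4,4,5,5-tetramethyl-1,3,2-dioxaborolan-2-yl)benzoate
Product: 10 methyl 2-hydroxy-4-iodo-3,6-dimethylbenzoate
Conditions: KI, CuI (10 mol %), 1,10-phenanthroline (20 mol %), MeOH/H2O 4:1, air, 80 °C
Reagents that add atoms: potassium iodide [K+].[I-]
Why: Copper-catalysed aerobic iododeboronation (aryl transfer from boron to copper, oxidation, C–I reductive elimination), which uses nucleophilic iodide and so should not iodinate the free C5' position para to the phenol as an electrophilic iodine source might.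

Step 9
Reactants: 10 methyl 2-hydroxy-4-iodo-3,6-dimethylbenzoate
Product: 11 2-hydroxy-4-iodo-3,6-dimethylbenzoic acid
Conditions: KOH, MeOH/H2O, reflux; then 2 M HCl
Reagents that add atoms: potassium hydroxide [K+].[OH-]
Why: Saponification of a salicylate ester, which proceeds despite the ortho methyl group; the aryl iodide is inert to aqueous hydroxide and the acid, lacking a para hydroxyl, should not decarboxylate.

Step 10
Reactants: 11 2-hydroxy-4-iodo-3,6-dimethylbenzoic acid
Product: 12 benzyl 2-(benzyloxy)-4-iodo-3,6-dimethylbenzoate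
Conditions: BnBr (2.5 equiv), K2CO3, DMF, 60 °C
Reagents that add atoms: benzyl bromide BrCc1ccccc1
Why: Double SN2 alkylation of the carboxylate and the phenoxide, which installs a benzyl ester and a benzyl ether that can later be removed together.

Step 11
Reactants: 12 benzyl 2-(benzyloxy)-4-iodo-3,6-dimethylbenzoate; 13 1,3,5-trimethoxybenzene
Product: 15 [3-(benzyloxy)-4-(benzyloxycarbonyl)-2,5-dimethylphenyl](2,4,6-trimethoxyphenyl)iodonium tosylate, via hydroxy(tosyloxy)iodane 14 (not isolated)
Conditions: mCPBA (1.1 equiv), TsOH·H2O (1.1 equiv), MeCN, 77 °C; then 13, 77 °C; Et2O trituration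
Reagents that add atoms: 4-toluenesulfonic acid Cc1ccc(S(=O)(=O)O)cc1
Why: One-pot oxidation of the aryl iodide to the hydroxy(tosyloxy)iodane 14 (its hydroxy ligand comes from mCPBA and leaves as water) followed by electrophilic aromatic substitution of the very nucleophilic trimethoxybenzene at trivalent iodine, which fixes iodine at C4' and outcompetes every other arene in the flask.

Step 12
Reactants: 6 2-(benzyloxy)-3-formyl-4-methoxy-6-methylbenzoic acid; 15 [3-(benzyloxy)-4-(benzyloxycarbonyl)-2,5-dimethylphenyl](2,4,6-trimethoxyphenyl)iodonium tosylate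
Product: 18 benzyl 2-(benzyloxy)-4-{[2-(benzyloxy)-3-formyl-4-methoxy-6-methylbenzoyl]oxy}-3,6-dimethylbenzoate (tribenzyl baeomycesic acid), via potassium carboxylate 16 (not isolated), via aryl(carboxylato)iodane 17 (not isolated)
Conditions: t-BuOK (1.0 equiv), toluene, rt; then 15 (1.1 equiv), 110 °C
Reagents that add atoms: none
Why: One equivalent of t-BuOK converts 6 into carboxylate 16, which exchanges with tosylate on trivalent iodine to give the T-shaped iodane 17; oxygen and the ipso carbon C4' of ring B then couple through a three-centre transition state and 2-iodo-1,3,5-trimethoxybenzene is expelled. The closest known reaction type is the metal-free O-arylation of carboxylic acids with unsymmetrical diaryliodonium salts, which tolerates congested acids and ortho-substituted aryl groups. The reacting atom is the carboxylate oxygen, which lies outside the pocket made by C2–OBn and C6–CH3, so the crowding that slows acyl transfer should matter little, and no acyl activation is needed. No ring is closed and no stereocentre is made. The step needs transfer of the ring B aryl and not the auxiliary: ring B is the electron-poorer ligand (ester para to iodine) and carries an ortho methyl group, while the electron-rich trimethoxyphenyl group resists ipso attack and leaves as the iodoarene. Both phenols are benzylated, so no phenoxide competes, and pre-forming 16 with exactly one equivalent of base keeps the aldehyde and the iodonium salt away from free alkoxide.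

Step 13
Reactants: 18 tribenzyl baeomycesic acid
Product: 19 baeomycesic acid
Conditions: H2 (1 atm), 10% Pd/C, EtOAc, rt
Reagents that add atoms: none
Why: Catalytic hydrogenolysis of the three benzylic C–O bonds (two aryl benzyl ethers, one benzyl ester); the formyl group, flanked by two oxygen substituents and chelated once O2 is free, should be reduced far more slowly, so the reaction is stopped after three equivalents of hydrogen.

**Compound list**

1 | orsellinic acid (2,4-dihydroxy-6-methylbenzoic acid) | Cc1cc(O)cc(O)c1C(=O)O | starting material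
2 | allyl 2,4-dihydroxy-6-methylbenzoate | C=CCOC(=O)c1c(C)cc(O)cc1O | intermediate
3 | allyl 3-formyl-2,4-dihydroxy-6-methylbenzoate | C=CCOC(=O)c1c(C)cc(O)c(C=O)c1O | intermediate
4 | allyl 3-formyl-2-hydroxy-4-methoxy-6-methylbenzoate | C=CCOC(=O)c1c(C)cc(OC)c(C=O)c1O | intermediate
5 | allyl 2-(benzyloxy)-3-formyl-4-methoxy-6-methylbenzoate | C=CCOC(=O)c1c(C)cc(OC)c(C=O)c1OCc1ccccc1 | intermediate
6 | 2-(benzyloxy)-3-formyl-4-methoxy-6-methylbenzoic acid | COc1cc(C)c(C(=O)O)c(OCc2ccccc2)c1C=O | intermediate
7 | methyl atrarate (methyl 2,4-dihydroxy-3,6-dimethylbenzoate) | COC(=O)c1c(C)cc(O)c(C)c1O | starting material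
8 | methyl 2-hydroxy-3,6-dimethyl-4-[(trifluoromethylsulfonyl)oxy]benzoate | COC(=O)c1c(C)cc(OS(=O)(=O)C(F)(F)F)c(C)c1O | intermediate
9 | methyl 2-hydroxy-3,6-dimethyl-4-(4,4,5,5-tetramethyl-1,3,2-dioxaborolan-2-yl)benzoate | COC(=O)c1c(C)cc(B2OC(C)(C)C(C)(C)O2)c(C)c1O | intermediate
10 | methyl 2-hydroxy-4-iodo-3,6-dimethylbenzoate | COC(=O)c1c(C)cc(I)c(C)c1O | intermediate
11 | 2-hydroxy-4-iodo-3,6-dimethylbenzoic acid | Cc1cc(I)c(C)c(O)c1C(=O)O | intermediate
12 | benzyl 2-(benzyloxy)-4-iodo-3,6-dimethylbenzoate | Cc1cc(I)c(C)c(OCc2ccccc2)c1C(=O)OCc1ccccc1 | intermediate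
13 | 1,3,5-trimethoxybenzene | COc1cc(OC)cc(OC)c1 | starting material
14 | benzyl 2-(benzyloxy)-4-[hydroxy(tosyloxy)iodanyl]-3,6-dimethylbenzoate | Cc1cc(I(O)OS(=O)(=O)c2ccc(C)cc2)c(C)c(OCc2ccccc2)c1C(=O)OCc1ccccc1 | intermediate (not isolated)
15 | [3-(benzyloxy)-4-(benzyloxycarbonyl)-2,5-dimethylphenyl](2,4,6-trimethoxyphenyl)iodonium tosylate | Cc1cc([I+]c2c(OC)cc(OC)cc2OC)c(C)c(OCc2ccccc2)c1C(=O)OCc1ccccc1.Cc1ccc(S(=O)(=O)[O-])cc1 | intermediate
16 | potassium 2-(benzyloxy)-3-formyl-4-methoxy-6-methylbenzoate | COc1cc(C)c(C(=O)[O-])c(OCc2ccccc2)c1C=O.[K+] | intermediate (not isolated)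
17 | [3-(benzyloxy)-4-(benzyloxycarbonyl)-2,5-dimethylphenyl][2-(benzyloxy)-3-formyl-4-methoxy-6-methylbenzoyloxy](2,4,6-trimethoxyphenyl)iodane | COc1cc(C)c(C(=O)OI(c2c(OC)cc(OC)cc2OC)c2cc(C)c(C(=O)OCc3ccccc3)c(OCc3ccccc3)c2C)c(OCc2ccccc2)c1C=O | intermediate (not isolated)
18 | benzyl 2-(benzyloxy)-4-{[2-(benzyloxy)-3-formyl-4-methoxy-6-methylbenzoyl]oxy}-3,6-dimethylbenzoate (tribenzyl baeomycesic acid) | COc1cc(C)c(C(=O)Oc2cc(C)c(C(=O)OCc3ccccc3)c(OCc3ccccc3)c2C)c(OCc2ccccc2)c1C=O | intermediate
19 | baeomycesic acid | COc1cc(C)c(C(=O)Oc2cc(C)c(C(=O)O)c(O)c2C)c(O)c1C=O | target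

**Step count**

Total steps: 13. Longest linear sequence: 8 steps (7 to 19, steps 6–13); the ring A branch (steps 1–5) joins at step 12.

**Steps most likely to fail**

Step 12 (key step). The ligand coupling may stall because salt 16 is poorly soluble or iodane 17 collapses slowly, and salt 15 may then break down by aryne formation or by transfer of the wrong aryl group. Fallback: form the ester from the acyl side. Setting out from iodide 12, Miyaura borylation (B2pin2, PdCl2(dppf), KOAc, dioxane, 90 °C) should give benzyl 2-(benzyloxy)-3,6-dimethyl-4-(4,4,5,5-tetramethyl-1,3,2-dioxaborolan-2-yl)benzoate F1. Oxidation (NaBO3·4H2O, THF/H2O, rt) should then give the phenol benzyl 2-(benzyloxy)-4-hydroxy-3,6-dimethylbenzoate F2. Acid 6 and F2 are condensed through the mixed trifluoroacetic anhydride (TFAA, toluene, rt), a known way to hindered depside esters, and the route is rejoined at 18.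

Step 13. Hydrogenation may run on into the formyl group (to hydroxymethyl or methyl) before the last benzyl group is cleaved. Fallback: non-reductive debenzylation of 18 with BCl3 and pentamethylbenzene as cation trap in CH2Cl2 at −78 °C. This should cleave the two chelation-activated benzyl ethers and the benzyl ester and, at this temperature, leave the C4 methyl ether. It sets out from 18, comes back at 19 and passes through no new compound (F0).

Step 8. Transfer of the ortho-methyl aryl group from boron to copper may be slow, so that protodeboronation or aerobic methoxylation takes over. Fallback: setting out from triflate 8, stannylation (Me3SnSnMe3, Pd(PPh3)4, LiCl, dioxane, 100 °C) should give methyl 2-hydroxy-3,6-dimethyl-4-(trimethylstannyl)benzoate F3. Ipso-iododestannylation with I2 (CH2Cl2, 0 °C) then returns the route at 10.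

**Further compounds**

F1 | step 12 | benzyl 2-(benzyloxy)-3,6-dimethyl-4-(4,4,5,5-tetramethyl-1,3,2-dioxaborolan-2-yl)benzoate | Cc1cc(B2OC(C)(C)C(C)(C)O2)c(C)c(OCc2ccccc2)c1C(=O)OCc1ccccc1
F2 | step 12 | benzyl 2-(benzyloxy)-4-hydroxy-3,6-dimethylbenzoate | Cc1cc(O)c(C)c(OCc2ccccc2)c1C(=O)OCc1ccccc1
F0 | step 13 | none | none
F3 | step 8 | methyl 2-hydroxy-3,6-dimethyl-4-(trimethylstannyl)benzoate | COC(=O)c1c(C)cc([Sn](C)(C)C)c(C)c1O
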